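**Strategy.** Ring B (C5, C6, C8, C9, C10) is treated as a [3+2] adduct. The three-carbon unit C5–C6–C8 is stored as a spirocyclopropane on the ring D cyclopentane: C5–C8 is a temporary bond and C5 carries the C3=C4(C19) acrylate. The two-carbon unit is the C9=C10 enoate (C20), tethered through C11–C12 to C13. A thiyl-radical vinylcyclopropane–alkene cycloaddition opens C5–C8 and forms C8–C9 (ring C, quaternary C8) and C5–C10 (ring B) in one operation, controlled by C13, C15 and C6. It returns the acrylate, on which a vinyl sulfone then builds ring A. The precursor is a spiro[2.4]heptane bearing both chains.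

Key step: step 10

Remark: gibberellin numbering (C-1 to C-20) is used; TBS = tert-butyldimethylsilyl; at C-15 "endo" means syn to C-9 and anti to C-7, which is the configuration of the target; the target is named here as 15-endo-hydroxygibberell-16-ene-7,19,20-trioic acid.

**Step 1**
Reactants: 1 (S)-4-[(tert-butyldimethylsilyl)oxy]cyclopent-2-en-1-one; 2 but-3-en-1-ylmagnesium bromide
Product: 4 (S)-4-(but-3-en-1-yl)cyclopent-2-en-1-one, via trans adduct 3 (not isolated)
Conditions: CuBr·SMe2 (10 mol %), THF, −78 °C; aq NH4Cl; then DBU, CH2Cl2, 0 °C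
Reagents that add atoms: none
Why: Copper-catalysed conjugate addition should occur anti to the silyloxy group and E1cB loss of silanolate then shifts the enone, so the old C–O centre is traded for the C-13 centre (conjugate addition–β-elimination).

**Step 2**
Reactants: 4 (S)-4-(but-3-en-1-yl)cyclopent-2-en-1-one; 5 diethoxy(methyl)silane; 6 2-[(tert-butyldimethylsilyl)oxy]acetaldehyde
Product: 8 (4R)-4-(but-3-en-1-yl)-2-{2-[(tert-butyldimethylsilyl)oxy]-1-hydroxyethyl}cyclopentan-1-one, via silyl enol ether 7 (not isolated)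
Conditions: Cu(OAc)2 (5 mol %), 1,2-bis(diphenylphosphino)benzene (5 mol %), toluene, 0 °C; then 6, Sc(OTf)3 (10 mol %), CH2Cl2, −78 °C; dilute aq HCl work-up
Reagents that add atoms: none
Why: Copper hydride 1,4-hydrosilylation should give the enol ether regiospecifically at the former α-carbon (future C-8), and a Mukaiyama aldol addition then attaches C-6/C-7 there; the two new centres are uncontrolled and are removed in step 3.

**Step 3**
Reactants: 8 (4R)-4-(but-3-en-1-yl)-2-{2-[(tert-butyldimethylsilyl)oxy]-1-hydroxyethyl}cyclopentan-1-one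
Product: 10 (2E,4R)-4-(but-3-en-1-yl)-2-{2-[(tert-butyldimethylsilyl)oxy]ethylidene}cyclopentan-1-one, via mesylate 9 (not isolated)
Conditions: MsCl, Et3N, CH2Cl2, 0 °C → rt
Reagents that add atoms: none
Why: Mesylation and E1cB elimination should give the conjugated exocyclic enone as the thermodynamically preferred E isomer (C-7 anti to the carbonyl, syn to C-14).

**Step 4**
Reactants: 10 (2E,4R)-4-(but-3-en-1-yl)-2-{2-[(tert-butyldimethylsilyl)oxy]ethylidene}cyclopentan-1-one; 11 methyl acrylate
Product: 12 methyl (2E)-5-[(1R,3E)-3-{2-[(tert-butyldimethylsilyl)oxy]ethylidene}-4-oxocyclopentyl]pent-2-enoate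
Conditions: second-generation Grubbs catalyst (5 mol %), CH2Cl2, 40 °C
Reagents that add atoms: none
Why: Olefin cross-metathesis of the terminal alkene with the acrylate should give the E-enoate (future C-9=C-10 with C-20), the trisubstituted enone alkene being inert.

**Step 5**
Reactants: 12 methyl (2E)-5-[(1R,3E)-3-{2-[(tert-butyldimethylsilyl)oxy]ethylidene}-4-oxocyclopentyl]pent-2-enoate
Product: 13 methyl (2E)-5-[(1R,3E,4R)-3-{2-[(tert-butyldimethylsilyl)oxy]ethylidene}-4-hydroxycyclopentyl]pent-2-enoate
Conditions: (S)-2-methyl-CBS-oxazaborolidine (0.2 equiv), catecholborane, toluene, −78 °C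
Reagents that add atoms: none
Why: Corey–Bakshi–Shibata 1,2-reduction of the enone under reagent control (alkylidene side as the large group) should set C-15 as R, with the hydroxyl cis to the C-13 chain.

**Step 6**
Reactants: 13 methyl (2E)-5-[(1R,3E,4R)-3-{2-[(tert-butyldimethylsilyl)oxy]ethylidene}-4-hydroxycyclopentyl]pent-2-enoate
Product: 14 methyl (2E)-5-[(1R,3E,4R)-4-[(tert-butyldimethylsilyl)oxy]-3-{2-[(tert-butyldimethylsilyl)oxy]ethylidene}cyclopentyl]pent-2-enoate
Conditions: TBSCl, imidazole, DMF, rt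
Reagents that add atoms: tert-butyldimethylsilyl chloride, C[Si](C)(Cl)C(C)(C)C
Why: Silylation of the allylic alcohol removes the O–H that would intercept the carbenoid of step 8 and provides the bulky group used for stereocontrol in steps 8 and 10.

**Step 7**
Reactants: 15 methyl chlorooxoacetate; 16 (trimethylsilyl)diazomethane
Product: 17 methyl 3-diazo-2-oxopropanoate
Conditions: MeCN/THF, 0 °C → rt
Reagents that add atoms: none
Why: Acylation of the diazoalkane by the acid chloride with loss of chlorotrimethylsilane should give the α-diazo ketone (diazo ketone synthesis).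

**Step 8**
Reactants: 14 methyl (2E)-5-[(1R,3E,4R)-4-[(tert-butyldimethylsilyl)oxy]-3-{2-[(tert-butyldimethylsilyl)oxy]ethylidene}cyclopentyl]pent-2-enoate; 17 methyl 3-diazo-2-oxopropanoate
Product: 18 spiro[2.4]heptane keto ester (cyclopropane C-8/C-6/C-5; C-5 carries C(=O)CO2Me; C-6 carries CH2OTBS syn to C-14; 15-OTBS cis to the C-13 chain)
Conditions: Rh2(OAc)4 (2 mol %), CH2Cl2, 40 °C, slow addition of 17
Reagents that add atoms: none
Why: The rhodium carbenoid should add stereospecifically to the electron-rich exocyclic alkene on the ring face anti to 15-OTBS and the C-13 chain, which together with the E geometry fixes C-6; the configuration at C-5 and at the spiro carbon is lost again in step 10 (carbenoid cyclopropanation).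

**Step 9**
Reactants: 18 spiro[2.4]heptane keto ester
Product: 19 spiro vinylcyclopropane (C-5 carries C(=CH2)CO2Me; otherwise as 18)
Conditions: Ph3PCH3Br, KN(SiMe3)2, THF, −78 → 0 °C
Reagents that add atoms: methyltriphenylphosphonium bromide, C[P+](c1ccccc1)(c1ccccc1)c1ccccc1.[Br-]
Why: Wittig methylenation should take place at the more electrophilic ketone carbonyl of the α-keto ester, giving the 2-cyclopropylacrylate in which C-3 is the new methylene.

**Step 10**
Reactants: 19 spiro vinylcyclopropane
Product: 22 rings B/C/D diester (15-endo-OTBS; 6β-CH2OTBS; H-5β and the 1-(methoxycarbonyl)vinyl group at 5α; H-9β; 10-CO2Me as C-10 epimers), via tertiary radical 20 (not isolated), via ester radical 21 (not isolated)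
Conditions: PhSSPh (0.2 equiv), AIBN (0.1 equiv), benzene, 80 °C, hν
Reagents that add atoms: none
Why: Reversible addition of PhS• to C-3 gives a cyclopropylcarbinyl radical that opens the C-5–C-8 bond to the tertiary C-8 radical 20; this closes ring C by 6-exo-trig addition to C-9 of the enoate (21), and the C-10 radical closes ring B by 5-exo-trig addition to C-5 of the allyl sulfide, after which β-scission returns PhS• and the acrylate. The closest known reaction type is the thiyl-radical-catalysed vinylcyclopropane–alkene [3+2] annulation. C-8 is set because the tether can reach the planar radical only from the face of the C-13 chain; C-9 should follow from a chair-like transition state in which the endo 15-OTBS group blocks the equatorial site, so that C-10 is axial and H-9 is β. C-5 should follow from allylic 1,3-strain at C-6 (H-6 eclipses the alkene, attack anti to C-7 gives H-5β and C-4 α), and C-6 is carried over unchanged. C-10 forms as an epimer mixture and is set again in step 11. The step needs cleavage of C-5–C-8 and not of C-5–C-6 (tertiary against secondary radical, both openings reversible) and a matched first addition (nucleophilic C-8 radical, enoate); the absence of a hydrogen donor lets the slower second closure finish.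

**Step 11**
Reactants: 22 rings B/C/D diester; 23 phenyl vinyl sulfone
Product: 25 tetracyclic sulfone (ring A closed; 2-SO2Ph; 10α-CO2Me; 4-CO2Me; mixture at C-2 and C-4), via sulfonyl carbanion 24 (not isolated)
Conditions: KN(SiMe3)2, THF, −78 °C; then 23, −78 → 0 °C; aq NH4Cl
Reagents that add atoms: none
Why: The only enolisable ester (C-10) should add to the vinyl sulfone from the β-face, anti to C-11 and to the C-5 side chain, which sets quaternary C-10 with C-20 α, and the α-sulfonyl carbanion then closes ring A by 6-endo-trig Michael addition to C-3 (Michael–Michael annulation).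

**Step 12**
Reactants: 25 tetracyclic sulfone
Product: 26 tetracyclic diester (C-2 now CH2; C-4 epimers)
Conditions: Mg, MeOH, 50 °C
Reagents that add atoms: none
Why: Single-electron reductive desulfonylation should remove the auxiliary sulfone without touching esters or silyl ethers.

**Step 13**
Reactants: 26 tetracyclic diester
Product: 27 4β-methyl tetracyclic diester (4α-CO2Me; 10α-CO2Me; 6β-CH2OTBS; 15-endo-OTBS; C-16 as CH2)
Conditions: LiN(iPr)2, THF/HMPA, −78 °C; then MeI
Reagents that add atoms: iodomethane, CI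
Why: The exocyclic ring A ester enolate should be methylated from the equatorial β-face because the axial α-face is blocked by the 1,3-diaxial C-20 ester, giving axial C-19 and equatorial C-18 (enolate alkylation).

**Step 14**
Reactants: 27 4β-methyl tetracyclic diester
Product: 28 7,15-diol 19,20-dimethyl ester
Conditions: aq HF, MeCN, rt
Reagents that add atoms: none
Why: Fluoride-assisted acid cleavage should remove both silyl ethers while the methyl esters survive.

**Step 15**
Reactants: 28 7,15-diol 19,20-dimethyl ester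
Product: 29 7-hydroxy-15-ketone 19,20-dimethyl ester (in equilibrium with its 7,15-hemiketal)
Conditions: NaOCl, AcOH, 0 °C → rt
Reagents that add atoms: none
Why: Hypochlorite in acetic acid oxidises secondary alcohols much faster than primary ones, so the 15-carbinol should be converted while the C-7 carbinol stays.

**Step 16**
Reactants: 29 7-hydroxy-15-ketone 19,20-dimethyl ester
Product: 31 7-hydroxy-16-methylene-15-ketone 19,20-dimethyl ester, via Mannich base 30 (not isolated)
Conditions: (CH2O)n, PhNHMe·CF3CO2H, THF, reflux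
Reagents that add atoms: formaldehyde (from paraformaldehyde), C=O
Why: Mannich reaction at C-16, the only enolisable α-position, followed by β-elimination of N-methylaniline should give the α-methylene ketone, which supplies C-17.

**Step 17**
Reactants: 31 7-hydroxy-16-methylene-15-ketone 19,20-dimethyl ester
Product: 32 7,15-endo-dihydroxy-16-ene 19,20-dimethyl ester
Conditions: Me4NBH(OAc)3, AcOH/MeCN, −20 °C → rt
Reagents that add atoms: none
Why: The acetoxyborohydride, which does not reduce ketones on its own, should exchange onto the C-7 hydroxyl and deliver hydride 1,2 to the exo face of C-15, giving the endo alcohol anti to C-7 (hydroxyl-directed Saksena–Evans reduction).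

**Step 18**
Reactants: 32 7,15-endo-dihydroxy-16-ene 19,20-dimethyl ester
Product: 33 15-endo-hydroxy-16-ene 7-carboxylic acid 19,20-dimethyl ester
Conditions: TEMPO (0.2 equiv), PhI(OAc)2, MeCN/H2O, rt
Reagents that add atoms: water, O
Why: Oxoammonium oxidation is selective for the primary alcohol, whose aldehyde could only form a strained trans-fused lactol with the anti 15-hydroxyl and is therefore oxidised on through its hydrate to the acid, while the hindered neopentyl allylic alcohol should remain.

**Step 19**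
Reactants: 33 15-endo-hydroxy-16-ene 7-carboxylic acid 19,20-dimethyl ester
Product: 34 15-endo-hydroxygibberell-16-ene-7,19,20-trioic acid (the target gibberellin)
Conditions: LiSPr, HMPA, 60 °C; then aq HCl
Reagents that add atoms: none
Why: Thiolate SN2 attack at the methyl carbons should cleave both hindered esters without attack at the neopentyl acyl carbons and without touching the allylic alcohol or the exocyclic alkene (nucleophilic ester dealkylation).

**Compound list**

1 | (S)-4-[(tert-butyldimethylsilyl)oxy]cyclopent-2-en-1-one | O=C1C=C[C@@H](O[Si](C)(C)C(C)(C)C)C1 | starting material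
2 | but-3-en-1-ylmagnesium bromide | C=CCC[Mg]Br | starting material
3 | (3S,4S)-3-(but-3-en-1-yl)-4-[(tert-butyldimethylsilyl)oxy]cyclopentan-1-one (trans) | O=C1C[C@H](CCC=C)[C@@H](O[Si](C)(C)C(C)(C)C)C1 | intermediate
4 | (S)-4-(but-3-en-1-yl)cyclopent-2-en-1-one | C1[C@@H](C=CC1=O)CCC=C | intermediate
5 | diethoxy(methyl)silane | C[SiH](OCC)OCC | starting material
6 | 2-[(tert-butyldimethylsilyl)oxy]acetaldehyde | O=CCO[Si](C)(C)C(C)(C)C | starting material
7 | {[(4R)-4-(but-3-en-1-yl)cyclopent-1-en-1-yl]oxy}diethoxy(methyl)silane | C1[C@@H](CC=C1O[Si](C)(OCC)OCC)CCC=C | intermediate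
8 | (4R)-4-(but-3-en-1-yl)-2-{2-[(tert-butyldimethylsilyl)oxy]-1-hydroxyethyl}cyclopentan-1-one (mixture at C-2 and the carbinol carbon) | C1[C@@H](CC(C(O)CO[Si](C)(C)C(C)(C)C)C1=O)CCC=C | intermediate
9 | methanesulfonate of 8 | C1[C@@H](CC(C(OS(C)(=O)=O)CO[Si](C)(C)C(C)(C)C)C1=O)CCC=C | intermediate
10 | (2E,4R)-4-(but-3-en-1-yl)-2-{2-[(tert-butyldimethylsilyl)oxy]ethylidene}cyclopentan-1-one | C1[C@@H](C/C(=C\CO[Si](C)(C)C(C)(C)C)C1=O)CCC=C | intermediate
11 | methyl acrylate | C=CC(=O)OC | starting material
12 | methyl (2E)-5-[(1R,3E)-3-{2-[(tert-butyldimethylsilyl)oxy]ethylidene}-4-oxocyclopentyl]pent-2-enoate | C1[C@@H](C/C(=C\CO[Si](C)(C)C(C)(C)C)C1=O)CC/C=C/C(=O)OC | intermediate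
13 | methyl (2E)-5-[(1R,3E,4R)-3-{2-[(tert-butyldimethylsilyl)oxy]ethylidene}-4-hydroxycyclopentyl]pent-2-enoate (OH cis to the chain) | C1[C@@H](C/C(=C\CO[Si](C)(C)C(C)(C)C)[C@@H]1O)CC/C=C/C(=O)OC | intermediate
14 | methyl (2E)-5-[(1R,3E,4R)-4-[(tert-butyldimethylsilyl)oxy]-3-{2-[(tert-butyldimethylsilyl)oxy]ethylidene}cyclopentyl]pent-2-enoate | C1[C@@H](C/C(=C\CO[Si](C)(C)C(C)(C)C)[C@@H]1O[Si](C)(C)C(C)(C)C)CC/C=C/C(=O)OC | intermediate
15 | methyl chlorooxoacetate | COC(=O)C(=O)Cl | starting material
16 | (trimethylsilyl)diazomethane | C[Si](C)(C)C=[N+]=[N-] | starting material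
17 | methyl 3-diazo-2-oxopropanoate | COC(=O)C(=O)C=[N+]=[N-] | intermediate
18 | spiro[2.4]heptane keto ester: ring D cyclopentane (C-8 spiro, C-14, C-13, C-16, C-15) spiro-fused at C-8 to the cyclopropane C-8/C-6/C-5; 15-OTBS cis to the C-13 chain CH2CH2CH=CHCO2Me (E); C-5 on the ring face anti to 15-OTBS and bearing C(=O)CO2Me; C-6 bearing CH2OTBS syn to C-14 and trans to the C-5 substituent | C1[C@@H](C[C@@]2([C@@H]1O[Si](C)(C)C(C)(C)C)[C@@H](CO[Si](C)(C)C(C)(C)C)[C@@H]2C(=O)C(=O)OC)CC/C=C/C(=O)OC | intermediate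
19 | spiro vinylcyclopropane: as 18 but C-5 bears C(=CH2)CO2Me | C1[C@@H](C[C@@]2([C@@H]1O[Si](C)(C)C(C)(C)C)[C@@H](CO[Si](C)(C)C(C)(C)C)[C@@H]2C(=C)C(=O)OC)CC/C=C/C(=O)OC | intermediate
20 | ring-opened tertiary C-8 radical carrying the C-5=C-4 allyl phenyl sulfide (alkene geometry not defined) | C1[C@@H](C[C]([C@@H]1O[Si](C)(C)C(C)(C)C)[C@@H](CO[Si](C)(C)C(C)(C)C)C=C(CSc3ccccc3)C(=O)OC)CC/C=C/C(=O)OC | intermediate
21 | bicyclo[3.2.1]octane C-10 ester radical (ring C closed, H-9β) | C1[C@@H]2CC[C@@H]([CH]C(=O)OC)[C@@](C2)([C@@H]1O[Si](C)(C)C(C)(C)C)[C@@H](CO[Si](C)(C)C(C)(C)C)C=C(CSc3ccccc3)C(=O)OC | intermediate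
22 | rings B/C/D diester: 15-endo-OTBS, 6β-CH2OTBS, H-5β, 5α-[1-(methoxycarbonyl)vinyl], H-9β, 10-CO2Me (10β drawn; C-10 epimers) | C1[C@@H]2CC[C@H]3[C@H](C(=O)OC)[C@@H](C(=C)C(=O)OC)[C@H](CO[Si](C)(C)C(C)(C)C)[C@]3(C2)[C@@H]1O[Si](C)(C)C(C)(C)C | intermediate
23 | phenyl vinyl sulfone | C=CS(=O)(=O)c1ccccc1 | starting material
24 | potassium α-sulfonyl carbanion: 22 bearing 10β-CH2CH(−)SO2Ph and 10α-CO2Me | C1[C@@H]2CC[C@H]3[C@@](C[CH-]S(=O)(=O)c4ccccc4)(C(=O)OC)[C@@H](C(=C)C(=O)OC)[C@H](CO[Si](C)(C)C(C)(C)C)[C@]3(C2)[C@@H]1O[Si](C)(C)C(C)(C)C.[K+] | intermediate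
25 | tetracyclic sulfone: gibberellane skeleton without C-17 and C-18; 2-SO2Ph, 4-CO2Me (mixture at C-2 and C-4), 10α-CO2Me, 6β-CH2OTBS, 15-endo-OTBS | C1[C@@H]2CC[C@H]3[C@]4(C(=O)OC)CC(S(=O)(=O)c5ccccc5)CC(C(=O)OC)[C@H]4[C@H](CO[Si](C)(C)C(C)(C)C)[C@]3(C2)[C@@H]1O[Si](C)(C)C(C)(C)C | intermediate
26 | tetracyclic diester: as 25 but C-2 is CH2 (C-4 epimers) | C1[C@@H]2CC[C@H]3[C@]4(C(=O)OC)CCCC(C(=O)OC)[C@H]4[C@H](CO[Si](C)(C)C(C)(C)C)[C@]3(C2)[C@@H]1O[Si](C)(C)C(C)(C)C | intermediate
27 | 4β-methyl-4α,10α-bis(methoxycarbonyl) tetracycle bearing 6β-CH2OTBS and 15-endo-OTBS (C-16 as CH2) | C1[C@@H]2CC[C@H]3[C@]4(C(=O)OC)CCC[C@@](C)(C(=O)OC)[C@H]4[C@H](CO[Si](C)(C)C(C)(C)C)[C@]3(C2)[C@@H]1O[Si](C)(C)C(C)(C)C | intermediate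
28 | 7,15-diol 19,20-dimethyl ester (6β-CH2OH, 15-endo-OH, C-16 as CH2) | C1[C@@H]2CC[C@H]3[C@]4(C(=O)OC)CCC[C@@](C)(C(=O)OC)[C@H]4[C@H](CO)[C@]3(C2)[C@@H]1O | intermediate
29 | 7-hydroxy-15-ketone 19,20-dimethyl ester | C1[C@@H]2CC[C@H]3[C@]4(C(=O)OC)CCC[C@@](C)(C(=O)OC)[C@H]4[C@H](CO)[C@]3(C2)C1=O | intermediate
30 | Mannich base: 29 bearing CH2N(CH3)Ph on C-16 | CN(c5ccccc5)CC1[C@@H]2CC[C@H]3[C@]4(C(=O)OC)CCC[C@@](C)(C(=O)OC)[C@H]4[C@H](CO)[C@]3(C2)C1=O | intermediate
31 | 7-hydroxy-16-methylene-15-ketone 19,20-dimethyl ester | C=C1[C@@H]2CC[C@H]3[C@]4(C(=O)OC)CCC[C@@](C)(C(=O)OC)[C@H]4[C@H](CO)[C@]3(C2)C1=O | intermediate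
32 | 7,15-endo-dihydroxy-16-ene 19,20-dimethyl ester | C=C1[C@@H]2CC[C@H]3[C@]4(C(=O)OC)CCC[C@@](C)(C(=O)OC)[C@H]4[C@H](CO)[C@]3(C2)[C@@H]1O | intermediate
33 | 15-endo-hydroxygibberell-16-ene-7,19,20-trioic acid 19,20-dimethyl ester (free 7-acid) | C=C1[C@@H]2CC[C@H]3[C@]4(C(=O)OC)CCC[C@@](C)(C(=O)OC)[C@H]4[C@H](C(=O)O)[C@]3(C2)[C@@H]1O | intermediate
34 | 15-endo-hydroxygibberell-16-ene-7,19,20-trioic acid (the target gibberellin; 4β-CH3, 4α-CO2H, 6β-CO2H, 10α-CO2H, H-5β, H-9β) | C=C1[C@@H]2CC[C@H]3[C@]4(C(=O)O)CCC[C@@](C)(C(=O)O)[C@H]4[C@H](C(=O)O)[C@]3(C2)[C@@H]1O | target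

**Step count and risks**

Total step count: 19. Longest linear sequence: 18 (steps 1–6 and 8–19; step 7 is a side branch).

Most likely to fail:

1. Step 10 (key step). The second ring closure joins an ester-stabilised radical to an electron-poor alkene; premature chain termination or loss of face selectivity at C-9 or C-5 may occur. Fallback, setting out from 19 and coming back at 22: the radical step is run with stoichiometric thiophenol (PhSH, AIBN, benzene, 80 °C), so that the chain stops after ring opening and the first 6-exo closure, and hydrogen transfer to C-10 gives the bicyclic allyl sulfide F1. Ring B is then closed in a separate polar step: deprotonation of the C-10 ester (KN(SiMe3)2, THF, −78 °C) and intramolecular SN2′ addition–elimination at C-5 with loss of thiophenolate gives 22.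

2. Step 8. Carbene dimerisation and C–H insertion may outrun cyclopropanation of the hindered trisubstituted alkene, or the face selectivity may erode. Fallback, setting out from 12 and coming back at 19: the cyclopropane is built on the enone before reduction by a Michael-initiated ring closure. The sulfonium ylide from methyl 2-(bromomethyl)acrylate and a camphor-derived chiral sulfide (Cs2CO3, MeCN) adds to C-6 and the enolate closes on the ylide carbon, giving the spiro vinylcyclopropyl ketone F2. Corey–Bakshi–Shibata reduction with the (S)-catalyst gives the endo alcohol F3, and silylation (TBSCl, imidazole) gives 19.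

3. Step 17. Hydride delivery through a seven-membered transition state may be too slow, so that no reduction occurs or undirected attack gives the wrong C-15 epimer.

Further compounds

F1 | step 10 | bicyclo[3.2.1]octane allyl sulfide: 21 with hydrogen at C-10 (C-10 as CH2CO2Me) | C1[C@@H]2CC[C@@H](CC(=O)OC)[C@@](C2)([C@@H]1O[Si](C)(C)C(C)(C)C)[C@@H](CO[Si](C)(C)C(C)(C)C)C=C(CSc3ccccc3)C(=O)OC
F2 | step 8 | spiro vinylcyclopropyl ketone: 19 with a C-15 ketone in place of CH–OTBS | C1[C@@H](C[C@@]2(C1=O)[C@@H](CO[Si](C)(C)C(C)(C)C)[C@@H]2C(=C)C(=O)OC)CC/C=C/C(=O)OC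
F3 | step 8 | spiro vinylcyclopropyl alcohol: 19 with free 15-endo-OH | C1[C@@H](C[C@@]2([C@@H]1O)[C@@H](CO[Si](C)(C)C(C)(C)C)[C@@H]2C(=C)C(=O)OC)CC/C=C/C(=O)OC
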